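Everything rests on cutting the bond between the benzylic methine and its unsubstituted phenyl. That methine joins C8 of ring A to C1' of ring D, and C1' lies between oxygenated C2' and C6', so the methine is the β-carbon of a propanoate whose CH2CO2Me becomes C1'–C2' of ring D. One rhodium-catalysed conjugate phenylation forms the bond and sets the methine configuration. Its precursor is the methyl (E)-cinnamate of ring A carrying O5 as benzyl ether, O7 and O8a as MOM ethers and bromine at C4a. Ring D is then grown from the ester; ring C is closed last by Mitsunobu inversion.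

Key step: step 6

Remarks on the chemistry
- Locants: rings A and C carry flavanone numbers, ring D primed numbers. MOM = methoxymethyl. ArA = 4-(benzyloxy)-3-bromo-2,6-bis(methoxymethoxy)-5-methylphenyl (ring A, bromine at the future C4a). ArD = 2,6-bis(benzyloxy)-4-methoxy-3-methylphenyl (benzylated ring D).
- Structure correction: in the target O5 is a free hydroxyl and the only methyl ether is at C4' of ring D. The oxygen para to the cinnamate carbon (future O5) is therefore a benzyl ether, not a methyl ether. It stays on until ring C is closed, so that only O8a can cyclise.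
- Bromine at C4a is a spectator in step 6. It later gives the C4a carbanion by exchange at −78 °C, which avoids a long metalation next to the triarylmethane C–H.
- Assumption: (S,S)-Ph-bod* is written for the diene ligand; a pilot run on 9 should fix which enantiomer gives the (3R) ester 11.
- The methine keeps one spatial arrangement from 11 to 25; its descriptor changes only because substituent priorities change.

Step 1
Reactants: 1 2-methylbenzene-1,3,5-triol (2-methylphloroglucinol)
Product: 3 2,4,6-trihydroxy-3-methylbenzaldehyde, via iminium chloride 2 (not isolated)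
Conditions: POCl3 (1.2 equiv), DMF (3 equiv), EtOAc, 0 °C → rt; then H2O, 60 °C
Reagents that add atoms: N,N-dimethylformamide CN(C)C=O; water O
Why: Vilsmeier–Haack formylation; the two free ring positions of 1 are equivalent and the iminium group deactivates the ring against a second attack, so hydrolysis should give one aldehyde.

Step 2
Reactants: 3 2,4,6-trihydroxy-3-methylbenzaldehyde
Product: 4 4-(benzyloxy)-2,6-dihydroxy-3-methylbenzaldehyde
Conditions: BnBr (1.05 equiv), CsHCO3 (1.5 equiv), MeCN, 60 °C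
Reagents that add atoms: benzyl bromide BrCc1ccccc1
Why: Williamson etherification under chelation control; the 4-OH is the only hydroxyl not hydrogen-bonded to the aldehyde and the most acidic one, so hydrogencarbonate should ionise and benzylate it alone.

Step 3
Reactants: 4 4-(benzyloxy)-2,6-dihydroxy-3-methylbenzaldehyde
Product: 5 4-(benzyloxy)-2,6-bis(methoxymethoxy)-3-methylbenzaldehyde
Conditions: NaH (2.5 equiv), MOMCl (2.6 equiv), DMF, 0 °C → rt
Reagents that add atoms: chloromethyl methyl ether COCCl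
Why: O-alkylation of both chelated phenoxides after full deprotonation (MOM ether formation); the aldehyde has no α-hydrogen and should be inert.

Step 4
Reactants: 5 4-(benzyloxy)-2,6-bis(methoxymethoxy)-3-methylbenzaldehyde
Product: 6 4-(benzyloxy)-3-bromo-2,6-bis(methoxymethoxy)-5-methylbenzaldehyde
Conditions: NBS (1.05 equiv), MeCN, 0 °C → rt, dark
Reagents that add atoms: N-bromosuccinimide O=C1CCC(=O)N1Br
Why: Electrophilic aromatic bromination at the single remaining ring position, which is activated by three ether oxygens and meta to the aldehyde.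

Step 5
Reactants: 6 4-(benzyloxy)-3-bromo-2,6-bis(methoxymethoxy)-5-methylbenzaldehyde; 7 trimethyl phosphonoacetate
Product: 9 methyl (2E)-3-[4-(benzyloxy)-3-bromo-2,6-bis(methoxymethoxy)-5-methylphenyl]prop-2-enoate, via sodium phosphonate carbanion 8 (not isolated)
Conditions: NaH (1.2 equiv), 7 (1.3 equiv), THF, 0 °C; then 6, 0 °C → rt
Reagents that add atoms: none
Why: Horner–Wadsworth–Emmons olefination; the stabilised phosphonate anion should give the (E)-enoate and is known to tolerate di-ortho-alkoxy benzaldehydes.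

Step 6
Reactants: 9 methyl (2E)-3-[4-(benzyloxy)-3-bromo-2,6-bis(methoxymethoxy)-5-methylphenyl]prop-2-enoate; 10 phenylboronic acid
Product: 11 methyl (3R)-3-[4-(benzyloxy)-3-bromo-2,6-bis(methoxymethoxy)-5-methylphenyl]-3-phenylpropanoate
Conditions: 10 (3 equiv), Rh(acac)(C2H4)2 (5 mol %), (S,S)-Ph-bod* [(1S,4S)-2,5-diphenylbicyclo[2.2.2]octa-2,5-diene] (5.5 mol %), KOH (0.3 equiv), 1,4-dioxane/H2O 10:1, 60 °C
Reagents that add atoms: none
Why: Phenyl passes from boron to a hydroxo(diene) complex of monovalent rhodium, the Ph–Rh bond adds syn across the enoate with phenyl going to the β-carbon, and water protonates the oxa-π-allyl rhodium to release 11 and regenerate Rh–OH. The closest known reaction type is the Hayashi–Miyaura asymmetric 1,4-addition of arylboronic acids to cinnamate esters and coumarins with chiral diene ligands. No ring is closed. The methine stereocentre is set by the C2-symmetric diene on rhodium, which should let the (E)-enoate bind through one enantioface only; the substrate has no other stereocentre. The step needs exclusive 1,4-addition to a single alkene geometry without touching C–Br: step 5 delivers the pure (E)-ester, the two ortho MOM ethers make the twisted aryl group locally symmetric so its rotation creates no second isomer, and aryl bromides are inert to aryl–rhodium species at 60 °C.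

Step 7
Reactants: 12 methyl 2-methyl-3-oxobutanoate (methyl 2-methylacetoacetate)
Product: 13 methyl (2E)-3-methoxy-2-methylbut-2-enoate
Conditions: HC(OMe)3 (1.5 equiv), H2SO4 (cat.), MeOH, rt → 50 °C; distillation
Reagents that add atoms: trimethyl orthoformate COC(OC)OC
Why: Acid-catalysed ketalisation by the orthoformate and loss of methanol (enol ether formation of a β-keto ester) should give the conjugated (E)-enol ether, and any double-bond isomer converges on the same dienolate in step 8.

Step 8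
Reactants: 11 methyl (3R)-3-[4-(benzyloxy)-3-bromo-2,6-bis(methoxymethoxy)-5-methylphenyl]-3-phenylpropanoate; 13 methyl (2E)-3-methoxy-2-methylbut-2-enoate
Product: 15 methyl (2E,7R)-7-ArA-3-methoxy-2-methyl-5-oxo-7-phenylhept-2-enoate, via lithium dienolate 14 (not isolated)
Conditions: 13 (3 equiv), LiN(i-Pr)2 (3 equiv), THF, −78 °C; then 11, −78 → −20 °C; aq NH4Cl
Reagents that add atoms: none
Why: Crossed Claisen condensation: the dienolate 14 should attack the ester of 11 through its unhindered γ-carbon (the α-carbon is fully substituted), deprotonation of the product by a second equivalent of 14 drives the acylation, and the methine is β to the carbonyl and not enolisable.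

Step 9
Reactants: 15 methyl (2E,7R)-7-ArA-3-methoxy-2-methyl-5-oxo-7-phenylhept-2-enoate
Product: 16 2-[(S)-ArA(phenyl)methyl]-5-methoxy-4-methylbenzene-1,3-diol
Conditions: NaOMe (4 equiv), MeOH, 65 °C; then AcOH to pH 6
Reagents that add atoms: none
Why: Dieckmann-type intramolecular Claisen condensation as in cyclohexane-1,3-dione syntheses: the enolate at C6 (future C1') attacks the ester held cis by the enol ether, and loss of methoxide with tautomerisation should give the resorcinol irreversibly, whereas O-acylation to the 2-pyrone and double-bond isomers remain reversible in methoxide.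

Step 10
Reactants: 16 2-[(S)-ArA(phenyl)methyl]-5-methoxy-4-methylbenzene-1,3-diol
Product: 17 1,3-bis(benzyloxy)-2-[(S)-ArA(phenyl)methyl]-5-methoxy-4-methylbenzene
Conditions: BnBr (2.5 equiv), K2CO3 (4 equiv), Bu4NI (cat.), DMF, 50 °C
Reagents that add atoms: benzyl bromide BrCc1ccccc1
Why: Williamson benzylation of both ring D phenols in a dipolar aprotic solvent (O- over C-alkylation), so that the organolithium step meets no acidic O–H and ring D stays masked until the final hydrogenolysis.

Step 11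
Reactants: 18 ethyl (3R)-3-hydroxy-3-phenylpropanoate
Product: 19 (3R)-3-hydroxy-N-methoxy-N-methyl-3-phenylpropanamide
Conditions: MeNHOMe·HCl (2 equiv), i-PrMgCl (5 equiv), THF, −20 → 0 °C; aq NH4Cl
Reagents that add atoms: N,O-dimethylhydroxylamine hydrochloride CNOC.Cl
Why: Direct Weinreb amidation of the ester by the chloromagnesium amide formed in the flask; the carbinol carbon is not involved, so its (R) configuration is kept.

Step 12
Reactants: 19 (3R)-3-hydroxy-N-methoxy-N-methyl-3-phenylpropanamide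
Product: 20 (3R)-3-[(tert-butyldimethylsilyl)oxy]-N-methoxy-N-methyl-3-phenylpropanamide
Conditions: TBSCl (1.3 equiv), imidazole (2.5 equiv), DMF, rt
Reagents that add atoms: tert-butyldimethylsilyl chloride CC(C)(C)[Si](C)(C)Cl
Why: Standard silylation of a secondary alcohol, which masks the hydroxyl against the aryllithium of step 13.

Step 13
Reactants: 17 1,3-bis(benzyloxy)-2-[(S)-ArA(phenyl)methyl]-5-methoxy-4-methylbenzene; 20 (3R)-3-[(tert-butyldimethylsilyl)oxy]-N-methoxy-N-methyl-3-phenylpropanamide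
Product: 22 (3R)-1-{2-(benzyloxy)-5-[(S)-ArD(phenyl)methyl]-4,6-bis(methoxymethoxy)-3-methylphenyl}-3-[(tert-butyldimethylsilyl)oxy]-3-phenylpropan-1-one, via aryllithium 21 (not isolated)
Conditions: n-BuLi (1.05 equiv), THF, −78 °C, 10 min; then 20 (1.3 equiv), −78 → −30 °C; aq NH4Cl
Reagents that add atoms: none
Why: Bromine–lithium exchange at −78 °C is faster than any deprotonation, and the di-ortho-alkoxy aryllithium 21 should acylate on the Weinreb amide, whose chelated tetrahedral adduct stops at the ketone (Weinreb ketone synthesis).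

Step 14
Reactants: 22 (3R)-1-{2-(benzyloxy)-5-[(S)-ArD(phenyl)methyl]-4,6-bis(methoxymethoxy)-3-methylphenyl}-3-[(tert-butyldimethylsilyl)oxy]-3-phenylpropan-1-one
Product: 23 (3R)-1-{2-(benzyloxy)-5-[(R)-ArD(phenyl)methyl]-4,6-dihydroxy-3-methylphenyl}-3-hydroxy-3-phenylpropan-1-one
Conditions: HCl (1 M in MeOH), THF, 0 °C → rt; stopped at full conversion
Reagents that add atoms: none
Why: Acid-catalysed acetal exchange should remove both MOM ethers (one activated by the ortho ketone, the other twisted out of conjugation) together with the alkyl silyl ether at room temperature, while the benzyl ethers and the carbinol configuration are unaffected.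

Step 15
Reactants: 23 (3R)-1-{2-(benzyloxy)-5-[(R)-ArD(phenyl)methyl]-4,6-dihydroxy-3-methylphenyl}-3-hydroxy-3-phenylpropan-1-one
Product: 24 (2S)-5-(benzyloxy)-8-[(R)-ArD(phenyl)methyl]-7-hydroxy-6-methyl-2-phenyl-2,3-dihydro-4H-chromen-4-one
Conditions: PPh3 (1.5 equiv), DIAD (1.5 equiv), THF, 0 °C → rt
Reagents that add atoms: none
Why: Intramolecular Mitsunobu etherification: the O8a phenol displaces the oxyphosphonium of the (R)-carbinol with inversion in a 6-exo closure to give the (2S)-flavanone, and only this ring can form because O5 is benzylated and O7 cannot reach the carbinol.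

Step 16
Reactants: 24 (2S)-5-(benzyloxy)-8-[(R)-ArD(phenyl)methyl]-7-hydroxy-6-methyl-2-phenyl-2,3-dihydro-4H-chromen-4-one
Product: 25 (2S)-8-[(S)-(2,6-dihydroxy-4-methoxy-3-methylphenyl)(phenyl)methyl]-5,7-dihydroxy-6-methyl-2-phenyl-2,3-dihydro-4H-chromen-4-one (CNP0111783.1)
Conditions: H2 (1 atm), Pd/C (10 %), EtOAc/MeOH, rt; stopped at full conversion
Reagents that add atoms: none
Why: Hydrogenolysis of the three aryl benzyl ethers under neutral conditions, which cleave faster than the cyclic benzylic C2–O1 bond, so both stereocentres and the chelated ketone should survive.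

Compound list
1 | 2-methylbenzene-1,3,5-triol (2-methylphloroglucinol) | Cc1c(O)cc(O)cc1O | starting material
2 | N-methyl-N-[(2,4,6-trihydroxy-3-methylphenyl)methylidene]methanaminium chloride | Cc1c(O)cc(O)c(C=[N+](C)C)c1O.[Cl-] | intermediate
3 | 2,4,6-trihydroxy-3-methylbenzaldehyde | Cc1c(O)cc(O)c(C=O)c1O | intermediate
4 | 4-(benzyloxy)-2,6-dihydroxy-3-methylbenzaldehyde | Cc1c(OCc2ccccc2)cc(O)c(C=O)c1O | intermediate
5 | 4-(benzyloxy)-2,6-bis(methoxymethoxy)-3-methylbenzaldehyde | Cc1c(OCc2ccccc2)cc(OCOC)c(C=O)c1OCOC | intermediate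
6 | 4-(benzyloxy)-3-bromo-2,6-bis(methoxymethoxy)-5-methylbenzaldehyde | Cc1c(OCc2ccccc2)c(Br)c(OCOC)c(C=O)c1OCOC | intermediate
7 | trimethyl phosphonoacetate | COC(=O)CP(=O)(OC)OC | starting material
8 | sodium (dimethoxyphosphoryl)(methoxycarbonyl)methanide | COC(=O)[CH-]P(=O)(OC)OC.[Na+] | intermediate
9 | methyl (2E)-3-[4-(benzyloxy)-3-bromo-2,6-bis(methoxymethoxy)-5-methylphenyl]prop-2-enoate | COC(=O)/C=C/c1c(OCOC)c(C)c(OCc2ccccc2)c(Br)c1OCOC | intermediate
10 | phenylboronic acid | OB(O)c1ccccc1 | starting material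
11 | methyl (3R)-3-[4-(benzyloxy)-3-bromo-2,6-bis(methoxymethoxy)-5-methylphenyl]-3-phenylpropanoate | COC(=O)C[C@H](c1ccccc1)c1c(OCOC)c(C)c(OCc2ccccc2)c(Br)c1OCOC | intermediate
12 | methyl 2-methyl-3-oxobutanoate | COC(=O)C(C)C(C)=O | starting material
13 | methyl (2E)-3-methoxy-2-methylbut-2-enoate | COC(=O)/C(C)=C(/OC)C | intermediate
14 | lithium 1,3-dimethoxy-2-methylbuta-1,3-dien-1-olate | COC(=C)C(C)=C([O-])OC.[Li+] | intermediate
15 | methyl (2E,7R)-7-[4-(benzyloxy)-3-bromo-2,6-bis(methoxymethoxy)-5-methylphenyl]-3-methoxy-2-methyl-5-oxo-7-phenylhept-2-enoate | COC(=O)/C(C)=C(/OC)CC(=O)C[C@H](c1ccccc1)c1c(OCOC)c(C)c(OCc2ccccc2)c(Br)c1OCOC | intermediate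
16 | 2-[(S)-[4-(benzyloxy)-3-bromo-2,6-bis(methoxymethoxy)-5-methylphenyl](phenyl)methyl]-5-methoxy-4-methylbenzene-1,3-diol | COc1cc(O)c([C@H](c2ccccc2)c2c(OCOC)c(C)c(OCc3ccccc3)c(Br)c2OCOC)c(O)c1C | intermediate
17 | 1,3-bis(benzyloxy)-2-[(S)-[4-(benzyloxy)-3-bromo-2,6-bis(methoxymethoxy)-5-methylphenyl](phenyl)methyl]-5-methoxy-4-methylbenzene | COc1cc(OCc2ccccc2)c([C@H](c2ccccc2)c2c(OCOC)c(C)c(OCc3ccccc3)c(Br)c2OCOC)c(OCc2ccccc2)c1C | intermediate
18 | ethyl (3R)-3-hydroxy-3-phenylpropanoate | CCOC(=O)C[C@@H](O)c1ccccc1 | starting material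
19 | (3R)-3-hydroxy-N-methoxy-N-methyl-3-phenylpropanamide | CON(C)C(=O)C[C@@H](O)c1ccccc1 | intermediate
20 | (3R)-3-[(tert-butyldimethylsilyl)oxy]-N-methoxy-N-methyl-3-phenylpropanamide | CON(C)C(=O)C[C@@H](O[Si](C)(C)C(C)(C)C)c1ccccc1 | intermediate
21 | aryllithium of 17 (lithium in place of bromine at C4a, all else unchanged) | COc1cc(OCc2ccccc2)c([C@H](c2ccccc2)c2c(OCOC)c(C)c(OCc3ccccc3)c([Li])c2OCOC)c(OCc2ccccc2)c1C | intermediate
22 | (3R)-1-{2-(benzyloxy)-5-[(S)-[2,6-bis(benzyloxy)-4-methoxy-3-methylphenyl](phenyl)methyl]-4,6-bis(methoxymethoxy)-3-methylphenyl}-3-[(tert-butyldimethylsilyl)oxy]-3-phenylpropan-1-one | COc1cc(OCc2ccccc2)c([C@H](c2ccccc2)c2c(OCOC)c(C)c(OCc3ccccc3)c(C(=O)C[C@@H](O[Si](C)(C)C(C)(C)C)c3ccccc3)c2OCOC)c(OCc2ccccc2)c1C | intermediate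
23 | (3R)-1-{2-(benzyloxy)-5-[(R)-[2,6-bis(benzyloxy)-4-methoxy-3-methylphenyl](phenyl)methyl]-4,6-dihydroxy-3-methylphenyl}-3-hydroxy-3-phenylpropan-1-one | COc1cc(OCc2ccccc2)c([C@H](c2ccccc2)c2c(O)c(C)c(OCc3ccccc3)c(C(=O)C[C@@H](O)c3ccccc3)c2O)c(OCc2ccccc2)c1C | intermediate
24 | (2S)-5-(benzyloxy)-8-[(R)-[2,6-bis(benzyloxy)-4-methoxy-3-methylphenyl](phenyl)methyl]-7-hydroxy-6-methyl-2-phenyl-2,3-dihydro-4H-chromen-4-one | COc1cc(OCc2ccccc2)c([C@H](c2ccccc2)c2c(O)c(C)c(OCc3ccccc3)c3c2O[C@H](c2ccccc2)CC3=O)c(OCc2ccccc2)c1C | intermediate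
25 | (2S)-8-[(S)-(2,6-dihydroxy-4-methoxy-3-methylphenyl)(phenyl)methyl]-5,7-dihydroxy-6-methyl-2-phenyl-2,3-dihydro-4H-chromen-4-one | COc1cc(O)c([C@H](c2ccccc2)c2c(O)c(C)c(O)c3c2O[C@H](c2ccccc2)CC3=O)c(O)c1C | target

Total step count: 16. Longest linear sequence: 13 steps (1–6, 8–10, 13–16); steps 7, 11 and 12 prepare the two side reagents.

Steps most likely to fail

Step 6. Insertion of the di-ortho-substituted β-aryl enoate into the phenyl–rhodium bond may be so slow that protodeboronation of 10 outruns addition, or the enantioface discrimination may be poor. The fallback is an auxiliary-controlled cuprate addition. It sets out from 9, which is saponified (LiOH, THF/H2O) to (2E)-3-ArA-prop-2-enoic acid F1. PivCl/Et3N converts this into the mixed pivalic anhydride F2, which acylates (S)-4-phenyl-1,3-oxazolidin-2-one (LiCl, Et3N, THF) to the imide (4S)-3-[(2E)-3-ArA-prop-2-enoyl]-4-phenyl-1,3-oxazolidin-2-one F3. PhMgBr/CuBr·SMe2 (THF/Me2S, −40 °C) should add phenyl anti to the C4 phenyl of the chelated s-cis imide and give (4S)-3-[(3R)-3-ArA-3-phenylpropanoyl]-4-phenyl-1,3-oxazolidin-2-one F4. NaOMe in MeOH at 0 °C releases the auxiliary and comes back to the route at 11.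

Step 9. O-acylation to the 4-methoxy-2-pyrone or retro-Claisen cleavage may outrun C-cyclisation of the hindered C6 enolate onto the deactivated ester. The fallback reverses the order of the two C–C bonds, so that the only six-membered closure available runs through carbon. It sets out from 11 and 13. Ester 13 is saponified (KOH, MeOH/H2O) to (2E)-3-methoxy-2-methylbut-2-enoic acid F5 and converted with (COCl)2/cat. DMF into (2E)-3-methoxy-2-methylbut-2-enoyl chloride F6. The lithium enolate of 11, F7 (LiN(i-Pr)2, 2 equiv, THF, −78 °C), is C-acylated by F6 to methyl (4E)-2-[(R)-ArA(phenyl)methyl]-5-methoxy-4-methyl-3-oxohex-4-enoate F8 (C1'–C6' bond first; the epimers at C2 are irrelevant). LiN(SiMe3)2 (2.5 equiv, −78 → 0 °C) then generates the vinylogous carbanion at the enol-ether methyl, which should close onto the ester (C3'→C2') and aromatise, coming back to the route at 16.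

Step 15. β-Elimination of the activated carbinol to the chalcone, or ionisation at the benzylic carbon, would erode the C2 configuration, and closure may be slow because O8a is hindered. The fallback sets C2 by catalyst-controlled conjugate arylation of a chromone. It sets out from 17: exchange to 21 (n-BuLi, −78 °C) and quenching with N-methoxy-N-methylacetamide give 1-{2-(benzyloxy)-5-[(S)-ArD(phenyl)methyl]-4,6-bis(methoxymethoxy)-3-methylphenyl}ethan-1-one F9. HCl in MeOH removes the MOM ethers to give 1-{2-(benzyloxy)-5-[(R)-ArD(phenyl)methyl]-4,6-dihydroxy-3-methylphenyl}ethan-1-one F10. Me2NCH(OMe)2 (toluene, 90 °C) gives (2E)-1-{2-(benzyloxy)-5-[(R)-ArD(phenyl)methyl]-4,6-dihydroxy-3-methylphenyl}-3-(dimethylamino)prop-2-en-1-one F11, which cyclises in AcOH/HCl to 5-(benzyloxy)-8-[(R)-ArD(phenyl)methyl]-7-hydroxy-6-methyl-4H-chromen-4-one F12. Asymmetric 1,4-addition of 10 with Pd(OCOCF3)2/t-BuPyOx (NH4PF6, ClCH2CH2Cl/H2O, 60 °C; ligand enantiomer chosen for 2S) should then come back to the route at 24.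

Further compounds
F1 | step 6 | (2E)-3-[4-(benzyloxy)-3-bromo-2,6-bis(methoxymethoxy)-5-methylphenyl]prop-2-enoic acid | OC(=O)/C=C/c1c(OCOC)c(C)c(OCc2ccccc2)c(Br)c1OCOC
F2 | step 6 | (2E)-3-[4-(benzyloxy)-3-bromo-2,6-bis(methoxymethoxy)-5-methylphenyl]prop-2-enoic 2,2-dimethylpropanoic anhydride | CC(C)(C)C(=O)OC(=O)/C=C/c1c(OCOC)c(C)c(OCc2ccccc2)c(Br)c1OCOC
F3 | step 6 | (4S)-3-[(2E)-3-[4-(benzyloxy)-3-bromo-2,6-bis(methoxymethoxy)-5-methylphenyl]prop-2-enoyl]-4-phenyl-1,3-oxazolidin-2-one | O=C1OC[C@H](c2ccccc2)N1C(=O)/C=C/c1c(OCOC)c(C)c(OCc2ccccc2)c(Br)c1OCOC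
F4 | step 6 | (4S)-3-[(3R)-3-[4-(benzyloxy)-3-bromo-2,6-bis(methoxymethoxy)-5-methylphenyl]-3-phenylpropanoyl]-4-phenyl-1,3-oxazolidin-2-one | O=C1OC[C@H](c2ccccc2)N1C(=O)C[C@H](c1ccccc1)c1c(OCOC)c(C)c(OCc2ccccc2)c(Br)c1OCOC
F5 | step 9 | (2E)-3-methoxy-2-methylbut-2-enoic acid | OC(=O)/C(C)=C(/OC)C
F6 | step 9 | (2E)-3-methoxy-2-methylbut-2-enoyl chloride | ClC(=O)/C(C)=C(/OC)C
F7 | step 9 | lithium enolate of 11 (lithium (3R)-3-ArA-1-methoxy-3-phenylprop-1-en-1-olate) | COC([O-])=C[C@H](c1ccccc1)c1c(OCOC)c(C)c(OCc2ccccc2)c(Br)c1OCOC.[Li+]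
F8 | step 9 | methyl (4E)-2-[(R)-[4-(benzyloxy)-3-bromo-2,6-bis(methoxymethoxy)-5-methylphenyl](phenyl)methyl]-5-methoxy-4-methyl-3-oxohex-4-enoate | COC(=O)C(C(=O)/C(C)=C(/OC)C)[C@H](c1ccccc1)c1c(OCOC)c(C)c(OCc2ccccc2)c(Br)c1OCOC
F9 | step 15 | 1-{2-(benzyloxy)-5-[(S)-[2,6-bis(benzyloxy)-4-methoxy-3-methylphenyl](phenyl)methyl]-4,6-bis(methoxymethoxy)-3-methylphenyl}ethan-1-one | COc1cc(OCc2ccccc2)c([C@H](c2ccccc2)c2c(OCOC)c(C)c(OCc3ccccc3)c(C(C)=O)c2OCOC)c(OCc2ccccc2)c1C
F10 | step 15 | 1-{2-(benzyloxy)-5-[(R)-[2,6-bis(benzyloxy)-4-methoxy-3-methylphenyl](phenyl)methyl]-4,6-dihydroxy-3-methylphenyl}ethan-1-one | COc1cc(OCc2ccccc2)c([C@H](c2ccccc2)c2c(O)c(C)c(OCc3ccccc3)c(C(C)=O)c2O)c(OCc2ccccc2)c1C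
F11 | step 15 | (2E)-1-{2-(benzyloxy)-5-[(R)-[2,6-bis(benzyloxy)-4-methoxy-3-methylphenyl](phenyl)methyl]-4,6-dihydroxy-3-methylphenyl}-3-(dimethylamino)prop-2-en-1-one | COc1cc(OCc2ccccc2)c([C@H](c2ccccc2)c2c(O)c(C)c(OCc3ccccc3)c(C(=O)/C=C/N(C)C)c2O)c(OCc2ccccc2)c1C
F12 | step 15 | 5-(benzyloxy)-8-[(R)-[2,6-bis(benzyloxy)-4-methoxy-3-methylphenyl](phenyl)methyl]-7-hydroxy-6-methyl-4H-chromen-4-one | COc1cc(OCc2ccccc2)c([C@H](c2ccccc2)c2c(O)c(C)c(OCc3ccccc3)c3c2OC=CC3=O)c(OCc2ccccc2)c1C
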